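The δ-lactone is closed last by forming O1–C8a from the acid side. In the dearomatised carbocycle, C8a is the methoxy-bearing terminus of the conjugated C7(=O)–C6=C5–C4a=C8a dienone, a doubly vinylogous methyl ester: the carboxyl oxygen of the C4 side chain adds there and methanol leaves. Only C8a carries a leaving group, so the pyranone must fuse beside the gem-diprenyl carbon C8 and not at O5. The precursor is a seco-acid, a 2-methoxy-3,3-diprenyl dienone with a (3S)-3-phenylpropanoic acid arm on C4a. C4 is set by an NHC-catalysed annulation that builds a temporary lactone on O5; it is opened during the dearomatising second prenylation.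

Key step: step 6

Remark: the labels O1, C2–C4, C4a, C5–C8, C8a, O5 and O7 always refer to the chromene numbering of the target, also for intermediates, whereas systematic names use each compound's own numbering. The sense of induction of the step 4 catalyst is assumed to be assigned in a first run with both antipodes, and the antipode that gives 4S is used.

Step 1
Reactants: 1 phloroglucinol; 2 (R)-2-methylbutanoic acid
Product: 4 (2R)-2-methyl-1-(2,4,6-trihydroxyphenyl)butan-1-one, via acid chloride 3 (not isolated)
Conditions: (COCl)2, cat. DMF, CH2Cl2, 0 °C to rt; then 1, AlCl3 (3.5 equiv), PhNO2–CH2Cl2, 0 to 40 °C; aq. HCl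
Reagents that add atoms: none
Why: Acid chloride formation without amine base (no ketene pathway) followed by Friedel–Crafts C-acylation of the symmetric triol should give a single regioisomer, the first acyl group deactivating the ring toward a second; the α-stereocentre comes from the chiral pool and is not exposed to base.

Step 2
Reactants: 4 (2R)-2-methyl-1-(2,4,6-trihydroxyphenyl)butan-1-one
Product: 5 (2R)-1-(2,6-dihydroxy-4-methoxyphenyl)-2-methylbutan-1-one
Conditions: Me2SO4 (1.05 equiv), K2CO3 (1.1 equiv), acetone, rt
Reagents that add atoms: dimethyl sulfate, COS(=O)(=O)OC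
Why: Williamson O-methylation should occur at the 4-OH, the most acidic hydroxyl and the only one not hydrogen-bonded to the ketone; the product keeps a local C2 axis, so its two free ring carbons are equivalent.

Step 3
Reactants: 5 (2R)-1-(2,6-dihydroxy-4-methoxyphenyl)-2-methylbutan-1-one; 6 prenyl bromide
Product: 7 (2R)-1-[2,6-dihydroxy-4-methoxy-3-(3-methylbut-2-en-1-yl)phenyl]-2-methylbutan-1-one
Conditions: aq. KOH (10%, 2.5 equiv), 0 °C; 6 (0.95 equiv), 0 °C to rt; then 1 M HCl, 0 °C
Reagents that add atoms: none
Why: C-alkylation of the ambident phenoxide (favoured in water, where the oxygen is solvated) should place one prenyl group on a free ring carbon ortho and para to the two phenoxide oxygens; the two free carbons are equivalent, so only one mono-C-prenyl regioisomer can form, and the slight deficit of 6 limits a second alkylation, unreacted 5 being recycled.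

Step 4
Reactants: 7 (2R)-1-[2,6-dihydroxy-4-methoxy-3-(3-methylbut-2-en-1-yl)phenyl]-2-methylbutan-1-one; 8 3-phenylprop-2-ynal
Product: 9 (4S)-7-hydroxy-5-methoxy-8-[(2R)-2-methylbutanoyl]-6-(3-methylbut-2-en-1-yl)-4-phenylchroman-2-one
Conditions: aminoindanol-derived N-mesityl triazolium chloride (10 mol%, antipode giving 4S), i-Pr2NEt (10 mol%), toluene–THF, 40 °C
Reagents that add atoms: none
Why: NHC-catalysed redox annulation of an ynal with a phenolic enol (Coates–Claisen type): the carbene turns 8 into an α,β-unsaturated acyl azolium, the phenol oxygen O5 adds, a [3,3] shift forms C4–C4a at the only free ring carbon (between OH and OMe), and acyl transfer back to O5 releases the catalyst, while adducts at O7, which has no free ortho carbon, cannot rearrange and should revert; the chiral triazolium blocks one face of the acyl azolium and so sets C4 as S under catalyst control.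

Step 5
Reactants: 9 (4S)-7-hydroxy-5-methoxy-8-[(2R)-2-methylbutanoyl]-6-(3-methylbut-2-en-1-yl)-4-phenylchroman-2-one; 6 prenyl bromide
Product: 11 (3S)-3-{6-hydroxy-2-methoxy-5-[(2R)-2-methylbutanoyl]-3,3-bis(3-methylbut-2-en-1-yl)-4-oxocyclohexa-1,5-dien-1-yl}-3-phenylpropanoic acid, via ring-opened phenol acid 10 (not isolated)
Conditions: aq. KOH (2 M, 5 equiv), 0 °C; then 6 (1.3 equiv), 0 °C to rt; then 1 M HCl to pH 3, 0 °C
Reagents that add atoms: potassium hydroxide (aqueous), [K+].[OH-]
Why: Hydroxide opens the aryl lactone to the phenoxide–carboxylate 10, whose prenyl-bearing carbon C8 (ortho to O7, para to O5) should be C-alkylated a second time (alkylative dearomatisation of an acylphloroglucinol); C4a, equally activated, is shielded by its branched benzylic substituent, the resulting delocalised β-triketone enolate resists further alkylation and protects the C8a methyl enol ether from hydroxide, and the carboxylate, a poor nucleophile in water, returns as the free acid on acidification.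

Step 6
Reactants: 11 (3S)-3-{6-hydroxy-2-methoxy-5-[(2R)-2-methylbutanoyl]-3,3-bis(3-methylbut-2-en-1-yl)-4-oxocyclohexa-1,5-dien-1-yl}-3-phenylpropanoic acid
Product: 12 (4S)-5-hydroxy-6-[(2R)-2-methylbutanoyl]-8,8-bis(3-methylbut-2-en-1-yl)-4-phenyl-3,4-dihydro-2H-chromene-2,7(8H)-dione
Conditions: PPTS (20 mol%), toluene, 5 Å MS, 60 °C, Ar
Reagents that add atoms: none
Why: Proton transfer to the dienone (C7=O or the acyl chelate) makes C8a oxocarbenium-like, the carbonyl oxygen of the carboxyl group adds to it, and the resulting C8a(OMe)(O-acyl) ketal loses methanol to restore C4a=C8a, so the lactone oxygen O1 stems from the acid and the oxygen that leaves is the methoxy one. The closest known reaction type is the acid-catalysed addition–elimination at the alkoxy carbon of a β-alkoxy enone (vinylogous transesterification), here with a carboxylic acid as nucleophile, akin to enol lactonisation of δ-keto acids through the pseudo-acid. The pyranone ring closes in a 6-exo-trig mode on the C8a=O+Me oxocarbenium, formally 6-endo-trig on the C4a=C8a enol ether. No stereocentre is formed, and C4 and the acyl α-carbon should not epimerise under weakly acidic conditions. The step needs site selectivity for C8a over C5 and over the prenyl alkenes: only C8a bears a leaving group, the C5 enol is locked in the hydrogen-bonded β-triketone, PPTS is too weak to protonate the trisubstituted alkenes at a useful rate, and the 5 Å sieves take up methanol so that it cannot reopen the enol lactone.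

Compound list
1 | phloroglucinol (benzene-1,3,5-triol) | Oc1cc(O)cc(O)c1 | starting material
2 | (R)-2-methylbutanoic acid | CC[C@@H](C)C(O)=O | starting material
3 | (R)-2-methylbutanoyl chloride | CC[C@@H](C)C(Cl)=O | intermediate (not isolated)
4 | (2R)-2-methyl-1-(2,4,6-trihydroxyphenyl)butan-1-one | CC[C@@H](C)C(=O)c1c(O)cc(O)cc1O | intermediate
5 | (2R)-1-(2,6-dihydroxy-4-methoxyphenyl)-2-methylbutan-1-one | CC[C@@H](C)C(=O)c1c(O)cc(OC)cc1O | intermediate
6 | prenyl bromide (1-bromo-3-methylbut-2-ene) | CC(C)=CCBr | starting material
7 | (2R)-1-[2,6-dihydroxy-4-methoxy-3-(3-methylbut-2-en-1-yl)phenyl]-2-methylbutan-1-one | CC[C@@H](C)C(=O)c1c(O)cc(OC)c(CC=C(C)C)c1O | intermediate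
8 | 3-phenylprop-2-ynal | O=CC#Cc1ccccc1 | starting material
9 | (4S)-7-hydroxy-5-methoxy-8-[(2R)-2-methylbutanoyl]-6-(3-methylbut-2-en-1-yl)-4-phenylchroman-2-one (temporary lactone on O5) | CC[C@@H](C)C(=O)c1c(O)c(CC=C(C)C)c(OC)c2c1OC(=O)C[C@H]2c1ccccc1 | intermediate
10 | (3S)-3-{2,4-dihydroxy-6-methoxy-3-[(2R)-2-methylbutanoyl]-5-(3-methylbut-2-en-1-yl)phenyl}-3-phenylpropanoic acid (present as potassium salt) | CC[C@@H](C)C(=O)c1c(O)c(CC=C(C)C)c(OC)c([C@@H](CC(O)=O)c2ccccc2)c1O | intermediate (not isolated)
11 | (3S)-3-{6-hydroxy-2-methoxy-5-[(2R)-2-methylbutanoyl]-3,3-bis(3-methylbut-2-en-1-yl)-4-oxocyclohexa-1,5-dien-1-yl}-3-phenylpropanoic acid | CC[C@@H](C)C(=O)C1=C(O)C([C@@H](CC(O)=O)c2ccccc2)=C(OC)C(CC=C(C)C)(CC=C(C)C)C1=O | intermediate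
12 | (4S)-5-hydroxy-6-[(2R)-2-methylbutanoyl]-8,8-bis(3-methylbut-2-en-1-yl)-4-phenyl-3,4-dihydro-2H-chromene-2,7(8H)-dione | CC[C@@H](C)C(=O)C1=C(O)C2=C(OC(=O)C[C@H]2c2ccccc2)C(CC=C(C)C)(CC=C(C)C)C1=O | target

Total step count: 6. Longest linear sequence: 6 steps (from phloroglucinol).

Steps most likely to fail

Step 5. The risk is O-alkylation of the phenoxides, ipso-alkylation at the substituted C4a, or a stalled alkylation at the already substituted C8 in the two-phase aqueous medium. The fallback sets out from 9 and comes back at 11. Compound 9 would be opened with LiOH in THF–water to the lithium salt of 10 and the solvent exchanged for THF. A Tsuji–Trost dearomative prenylation with Pd(PPh3)4 (5 mol%) and tert-butyl (3-methylbut-2-en-1-yl) carbonate (1.3 equiv) would follow. Under Pd(0), O-prenyl ethers and the prenyl ester are re-ionised, so the alkylation should drain to carbon, and attack at the unsubstituted allyl terminus should give a normal prenyl group. Acidification would give 11. No new compound is made on this way.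

Step 4. The risk is acyl transfer to a phenol oxygen without the C–C bond-forming shift (redox esterification), slow reaction of the chelated, hindered phenol, or weak facial control at C4. The fallback sets out from 7 and comes back at 9. Compound 7 and (E)-cinnamaldehyde would be combined under iminium catalysis with a diphenylprolinol trimethylsilyl ether (antipode giving 4S) and benzoic acid in toluene. This is a Friedel–Crafts-type conjugate addition of the electron-rich phenol at its only free ring carbon, followed by hemiacetal closure, and should give (4S)-2,7-dihydroxy-5-methoxy-8-[(2R)-2-methylbutanoyl]-6-(3-methylbut-2-en-1-yl)-4-phenylchromane F1 as a mixture at C2. Oxidation of the lactol with Ag2CO3 on Celite in hot toluene should then give 9.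

Step 6. The risk is acid-induced cyclisation of a prenyl group onto the O7 enol, water-forming closure at O5 instead of methanol-forming closure at C8a, or methanolysis of the enol lactone once formed. The fallback sets out from 11 and comes back at 12. LiCl in DMF at 80 °C would remove the enol-ether methyl group by SN2 attack at carbon to give the trione acid (3S)-3-{2,6-dihydroxy-5-[(2R)-2-methylbutanoyl]-3,3-bis(3-methylbut-2-en-1-yl)-4-oxocyclohexa-1,5-dien-1-yl}-3-phenylpropanoic acid F2. EDC·HCl and DMAP in CH2Cl2 would then activate the carboxyl group, and the free, non-chelated C8a enol should close the ring from the acyl side to give 12. The O5-closed isomer, if formed, would be removed by chromatography.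

Further compounds
F0 | step 5 | none | none
F1 | step 4 | (4S)-2,7-dihydroxy-5-methoxy-8-[(2R)-2-methylbutanoyl]-6-(3-methylbut-2-en-1-yl)-4-phenylchromane (lactol, mixture at C2) | CC[C@@H](C)C(=O)c1c(O)c(CC=C(C)C)c(OC)c2c1OC(O)C[C@H]2c1ccccc1
F2 | step 6 | (3S)-3-{2,6-dihydroxy-5-[(2R)-2-methylbutanoyl]-3,3-bis(3-methylbut-2-en-1-yl)-4-oxocyclohexa-1,5-dien-1-yl}-3-phenylpropanoic acid | CC[C@@H](C)C(=O)C1=C(O)C([C@@H](CC(O)=O)c2ccccc2)=C(O)C(CC=C(C)C)(CC=C(C)C)C1=O
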